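**Plan**
- Retrosynthesis: the phenols are unmasked last (three benzyl ethers and the 5-methyl ether of unit 1, the 7-methoxyflavanone), and both C4 ketones are traced back to silyl-protected carbinols. The O1–C8a aryl ether bond of unit 1 is cut next, then its C3–C4 bond (aldol). The same two bonds of unit 2 (the 5,7-dihydroxyflavanone) follow, and the diaryl ether C–O bond between the two B rings is cut last.
- Enabling feature: O1 of each flavanone is an ether oxygen bonded to the aromatic carbon C8a of ring A. A bromine on C8a therefore lets the C2 carbinol oxygen be arylated while every bond at C2 stays intact.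
- Forward: SNAr joins the B rings, with ring B of unit 1 carried as a nitrile so that only one methyl ketone is present. Aldol, silylation, transfer hydrogenation and palladium etherification build the pyran ring of unit 2. The nitrile then becomes the second methyl ketone and the same four operations build the pyran ring of unit 1, after which desilylation, oxidation and ether cleavage finish the route.
- Stereochemistry: both 2S centres come from transfer hydrogenation of the aryl ketones with RuCl(p-cymene)[(S,S)-TsDPEN] and are retained in the ring closures. The C4 carbinol centres are not controlled and disappear on oxidation.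

Key step: step 14

Remark: the (S,S)-TsDPEN ruthenium catalyst is assumed to reduce the aryl ketones of steps 8 and 13 in the same sense as simple aryl alkyl ketones (hydride to the Re face, S carbinol). Every compound with a C4 silyloxy or hydroxy group is carried as a mixture of C4 epimers. Bn = benzyl, TBS = tert-butyldimethylsilyl.

**Route**

Step 1
Reactants: 1 5-bromoresorcinol
Product: 2 1,3-bis(benzyloxy)-5-bromobenzene
Conditions: BnBr, K2CO3, DMF, rt to 60 °C
Reagents that add atoms: benzyl bromide BrCc1ccccc1
Why: Williamson ether synthesis, in which both phenoxides of 1 are alkylated by the benzylic bromide under carbonate conditions that leave the aryl bromide untouched.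

Step 2
Reactants: 2 1,3-bis(benzyloxy)-5-bromobenzene
Product: 4 2,4-bis(benzyloxy)-6-bromobenzaldehyde, via iminium chloride 3 (not isolated)
Conditions: POCl3, DMF, 0 to 80 °C; then H2O
Reagents that add atoms: N,N-dimethylformamide CN(C)C=O; water O
Why: Vilsmeier–Haack formylation, in which the chloroiminium ion attacks the ring carbon that is ortho to one benzyloxy group and para to the other (the site between the two ethers being more hindered), and hydrolysis of the iminium salt should release the aldehyde with bromine ortho to the formyl group.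

Step 3
Reactants: 5 1-bromo-3,5-dimethoxybenzene
Product: 7 2-bromo-4,6-dimethoxybenzaldehyde, via iminium chloride 6 (not isolated)
Conditions: POCl3, DMF, 0 to 90 °C; then H2O
Reagents that add atoms: N,N-dimethylformamide CN(C)C=O; water O
Why: Vilsmeier–Haack formylation with the same regiochemical preference as in step 2, the carbon ortho to bromine being activated by both methoxy groups and less crowded than the carbon between them.

Step 4
Reactants: 8 3,4-dihydroxybenzonitrile
Product: 9 4-(benzyloxy)-3-hydroxybenzonitrile
Conditions: BnBr (1 equiv), NaHCO3, NaI (cat.), DMF, 40 °C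
Reagents that add atoms: benzyl bromide BrCc1ccccc1
Why: Regioselective Williamson etherification, in which the weak base ionises mainly the more acidic hydroxyl para to the nitrile, so one equivalent of benzyl bromide should alkylate O4 and leave O3 free.

Step 5
Reactants: 9 4-(benzyloxy)-3-hydroxybenzonitrile; 10 4-fluoroacetophenone
Product: 11 3-(4-acetylphenoxy)-4-(benzyloxy)benzonitrile
Conditions: K2CO3, DMF, 120 °C
Reagents that add atoms: none
Why: Nucleophilic aromatic substitution by addition–elimination, in which the para-acetyl group stabilises the Meisenheimer adduct so that the phenoxide of 9 displaces fluoride, while the nitrile keeps the future acetyl group of unit 1 masked.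

Step 6
Reactants: 11 3-(4-acetylphenoxy)-4-(benzyloxy)benzonitrile; 4 2,4-bis(benzyloxy)-6-bromobenzaldehyde
Product: 13 3-{4-[3-(2,4-bis(benzyloxy)-6-bromophenyl)-3-hydroxypropanoyl]phenoxy}-4-(benzyloxy)benzonitrile (racemic carbinol), via lithium enolate 12 (not isolated)
Conditions: LiN(iPr)2, THF, −78 °C; then 4, −78 °C; AcOH quench at −78 °C
Reagents that add atoms: none
Why: Directed crossed aldol addition, in which the kinetic lithium enolate of the only enolisable ketone adds to the non-enolisable aldehyde and a cold acidic quench should prevent retro-aldol cleavage or dehydration; the new carbinol centre (later C4 of unit 2) forms as a racemate, which is harmless because it ends as a ketone.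

Step 7
Reactants: 13 the beta-hydroxy ketone from step 6
Product: 14 3-{4-[3-(2,4-bis(benzyloxy)-6-bromophenyl)-3-(tert-butyldimethylsilyloxy)propanoyl]phenoxy}-4-(benzyloxy)benzonitrile (racemic)
Conditions: TBSOTf, 2,6-lutidine, CH2Cl2, −78 to 0 °C
Reagents that add atoms: tert-butyldimethylsilyl trifluoromethanesulfonate CC(C)(C)[Si](C)(C)OS(=O)(=O)C(F)(F)F
Why: Silylation of a hindered secondary benzylic alcohol with a silyl triflate and a hindered pyridine base, which blocks retro-aldol cleavage and fixes C4 at the protected alcohol oxidation level.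

Step 8
Reactants: 14 the beta-silyloxy ketone from step 7
Product: 15 3-{4-[(1S)-3-(2,4-bis(benzyloxy)-6-bromophenyl)-3-(tert-butyldimethylsilyloxy)-1-hydroxypropyl]phenoxy}-4-(benzyloxy)benzonitrile (both epimers at the silyloxy carbon)
Conditions: RuCl(p-cymene)[(S,S)-TsDPEN] (cat.), HCO2H/Et3N (1:1), DMF, 40 °C
Reagents that add atoms: none
Why: Noyori–Ikariya asymmetric transfer hydrogenation, in which the ruthenium hydride and the ligand N–H deliver hydrogen to the Re face of the aryl ketone under catalyst control (aryl to arene CH/pi contact), which should give the S carbinol for either configuration of the remote silyloxy centre, while the amine-rich formate medium spares the acid-labile benzylic silyl ether, the nitrile and the aryl bromide.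

Step 9
Reactants: 15 the (S)-carbinol from step 8
Product: 16 4-(benzyloxy)-3-{4-[(2S)-5,7-bis(benzyloxy)-4-(tert-butyldimethylsilyloxy)chroman-2-yl]phenoxy}benzonitrile (both C4 epimers)
Conditions: Pd(OAc)2 (cat.), rac-2-(di-tert-butylphosphino)-1,1'-binaphthyl (cat.), Cs2CO3, toluene, 80 °C
Reagents that add atoms: none
Why: Buchwald–Hartwig intramolecular C–O coupling, in which zerovalent palladium inserts into the C–Br bond, the carbinol oxygen binds as its alkoxide and reductive elimination closes the pyran ring of unit 2 (O1–C8a) without breaking the C2–O bond, so the S configuration is retained.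

Step 10
Reactants: 16 the unit 2 flavan nitrile from step 9
Product: 18 1-[4-(benzyloxy)-3-{4-[(2S)-5,7-bis(benzyloxy)-4-(tert-butyldimethylsilyloxy)chroman-2-yl]phenoxy}phenyl]ethanone (both C4 epimers), via N-lithio ketimine 17 (not isolated)
Conditions: MeLi, THF, −78 to 0 °C; then AcOH/NaOAc buffer (pH 5), THF/H2O, 0 °C to rt
Reagents that add atoms: methyllithium C[Li]; water O
Why: Addition of an organolithium to an aryl nitrile, which stops at the N-lithio ketimine because this anion does not accept a second nucleophile, and mildly acidic hydrolysis of the imine should release the methyl ketone without ionising the benzylic silyl ether.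

Step 11
Reactants: 18 the methyl ketone from step 10; 7 2-bromo-4,6-dimethoxybenzaldehyde
Product: 20 3-(2-bromo-4,6-dimethoxyphenyl)-3-hydroxy-1-[4-(benzyloxy)-3-{4-[(2S)-5,7-bis(benzyloxy)-4-(tert-butyldimethylsilyloxy)chroman-2-yl]phenoxy}phenyl]propan-1-one (both carbinol epimers), via lithium enolate 19 (not isolated)
Conditions: LiN(iPr)2, THF, −78 °C; then 7, −78 °C; AcOH quench at −78 °C
Reagents that add atoms: none
Why: Directed crossed aldol addition of the kinetic lithium enolate to a non-enolisable aldehyde, as in step 6; the new carbinol centre (later C4 of unit 1) is not controlled and is oxidised later.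

Step 12
Reactants: 20 the beta-hydroxy ketone from step 11
Product: 21 3-(2-bromo-4,6-dimethoxyphenyl)-3-(tert-butyldimethylsilyloxy)-1-[4-(benzyloxy)-3-{4-[(2S)-5,7-bis(benzyloxy)-4-(tert-butyldimethylsilyloxy)chroman-2-yl]phenoxy}phenyl]propan-1-one
Conditions: TBSOTf, 2,6-lutidine (excess), CH2Cl2, −78 °C
Reagents that add atoms: tert-butyldimethylsilyl trifluoromethanesulfonate CC(C)(C)[Si](C)(C)OS(=O)(=O)C(F)(F)F
Why: Silyl triflate silylation of the hindered secondary benzylic alcohol, buffered by excess lutidine at low temperature so that the silyl ether already present in unit 2 is not activated.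

Step 13
Reactants: 21 the beta-silyloxy ketone from step 12
Product: 22 (1S)-3-(2-bromo-4,6-dimethoxyphenyl)-3-(tert-butyldimethylsilyloxy)-1-[4-(benzyloxy)-3-{4-[(2S)-5,7-bis(benzyloxy)-4-(tert-butyldimethylsilyloxy)chroman-2-yl]phenoxy}phenyl]propan-1-ol
Conditions: RuCl(p-cymene)[(S,S)-TsDPEN] (cat.), HCO2H/Et3N (1:1), DMF, 40 °C
Reagents that add atoms: none
Why: Noyori–Ikariya asymmetric transfer hydrogenation under catalyst control, as in step 8, which should deliver hydride to the Re face of the aryl ketone and set the S carbinol that becomes C2 of unit 1.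

Step 14
Reactants: 22 the (S)-carbinol from step 13
Product: 23 (2S)-2-[4-(benzyloxy)-3-{4-[(2S)-5,7-bis(benzyloxy)-4-(tert-butyldimethylsilyloxy)chroman-2-yl]phenoxy}phenyl]-4-(tert-butyldimethylsilyloxy)-5,7-dimethoxychroman
Conditions: Pd(OAc)2 (cat.), rac-2-(di-tert-butylphosphino)-1,1'-binaphthyl (cat.), Cs2CO3, toluene, 80 °C
Reagents that add atoms: none
Why: Zerovalent palladium, formed in the flask from Pd(OAc)2 and the bulky di-tert-butyl biaryl phosphine, inserts into the C8a–Br bond of ring A, the C2 hydroxyl binds to the arylpalladium bromide and is deprotonated by Cs2CO3, and C–O reductive elimination from the seven-membered oxapalladacycle forms O1–C8a. The closest known reaction type is the palladium-catalysed intramolecular etherification of aryl bromides by secondary alcohols (Buchwald–Hartwig C–O coupling), which gives chromans without loss of carbinol configuration. The pyran ring of unit 1 closes in a 6-exo sense, the chain oxygen attacking the ring carbon that carries the leaving group, and no other ring size is within reach of the three-carbon tether. No stereocentre is formed: none of the bonds at C2 is broken, so the S configuration from step 13 is carried through, and the two C4 silyloxy centres stay as epimer mixtures that step 16 removes. The step needs reductive elimination to outrun beta-hydride elimination of the secondary benzylic alkoxide, which the electron-rich, sterically demanding ligand favours and the ortho-branched tether assists by holding oxygen next to palladium. Site selectivity is built into 22, which has one free hydroxyl, one carbon–bromine bond and, with C4 at the silyl ether level in both units, no ketone that could enolise, eliminate or open a pyran ring under the carbonate base.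

Step 15
Reactants: 23 the protected bis(4-silyloxyflavan) from step 14
Product: 24 (2S)-2-[4-(benzyloxy)-3-{4-[(2S)-5,7-bis(benzyloxy)-4-hydroxychroman-2-yl]phenoxy}phenyl]-5,7-dimethoxychroman-4-ol
Conditions: Bu4NF, THF, rt
Reagents that add atoms: none
Why: Fluoride-induced desilylation, driven by Si–F bond formation, which should cleave both benzylic silyl ethers under non-acidic conditions that neither ionise the electron-rich flavan-4-ols nor touch C2.

Step 16
Reactants: 24 the bis(flavan-4-ol) from step 15
Product: 25 (2S)-2-[4-(benzyloxy)-3-{4-[(2S)-5,7-bis(benzyloxy)-4-oxochroman-2-yl]phenoxy}phenyl]-5,7-dimethoxychroman-4-one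
Conditions: Dess–Martin periodinane, NaHCO3, CH2Cl2, 0 °C to rt
Reagents that add atoms: none
Why: Dess–Martin oxidation of both secondary benzylic alcohols to aryl ketones under buffered conditions, which removes the two C4 stereocentres and, with no base and no free phenol present, should leave the C2 centres of the new flavanones intact.

Step 17
Reactants: 25 the protected bis-flavanone from step 16
Product: 26 7-O-methyltetrahydroochnaflavone, (2S)-5-hydroxy-2-[4-hydroxy-3-{4-[(2S)-5,7-dihydroxy-4-oxochroman-2-yl]phenoxy}phenyl]-7-methoxychroman-4-one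
Conditions: BCl3, C6HMe5, CH2Cl2, −78 to 0 °C; then MeOH/H2O
Reagents that add atoms: none
Why: Lewis-acid ether cleavage, in which BCl3 removes the three benzyl ethers at low temperature while pentamethylbenzene traps the benzyl cations (Friedel–Crafts scavenging), and on warming cleaves only the methyl ether peri to the C4 carbonyl of unit 1 through its six-membered boron chelate, so the 7-methoxy group should survive.

**Compound list**

1 | 5-bromoresorcinol | Oc1cc(O)cc(Br)c1 | starting material
2 | 1,3-bis(benzyloxy)-5-bromobenzene | Brc1cc(OCc2ccccc2)cc(OCc2ccccc2)c1 | intermediate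
3 | N-[2,4-bis(benzyloxy)-6-bromobenzylidene]-N-methylmethanaminium chloride | C[N+](C)=Cc1c(Br)cc(OCc2ccccc2)cc1OCc1ccccc1.[Cl-] | intermediate
4 | 2,4-bis(benzyloxy)-6-bromobenzaldehyde | O=Cc1c(Br)cc(OCc2ccccc2)cc1OCc1ccccc1 | intermediate
5 | 1-bromo-3,5-dimethoxybenzene | COc1cc(Br)cc(OC)c1 | starting material
6 | N-(2-bromo-4,6-dimethoxybenzylidene)-N-methylmethanaminium chloride | C[N+](C)=Cc1c(Br)cc(OC)cc1OC.[Cl-] | intermediate
7 | 2-bromo-4,6-dimethoxybenzaldehyde | O=Cc1c(Br)cc(OC)cc1OC | intermediate
8 | 3,4-dihydroxybenzonitrile | N#Cc1ccc(O)c(O)c1 | starting material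
9 | 4-(benzyloxy)-3-hydroxybenzonitrile | N#Cc1ccc(OCc2ccccc2)c(O)c1 | intermediate
10 | 4-fluoroacetophenone | CC(=O)c1ccc(F)cc1 | starting material
11 | 3-(4-acetylphenoxy)-4-(benzyloxy)benzonitrile | CC(=O)c1ccc(Oc2cc(C#N)ccc2OCc2ccccc2)cc1 | intermediate
12 | lithium enolate of 11 | [Li+].[O-]C(=C)c1ccc(Oc2cc(C#N)ccc2OCc2ccccc2)cc1 | intermediate
13 | 3-{4-[3-(2,4-bis(benzyloxy)-6-bromophenyl)-3-hydroxypropanoyl]phenoxy}-4-(benzyloxy)benzonitrile, racemic | N#Cc1ccc(OCc2ccccc2)c(Oc2ccc(C(=O)CC(O)c3c(Br)cc(OCc4ccccc4)cc3OCc3ccccc3)cc2)c1 | intermediate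
14 | tert-butyldimethylsilyl ether of 13, racemic | N#Cc1ccc(OCc2ccccc2)c(Oc2ccc(C(=O)CC(O[Si](C)(C)C(C)(C)C)c3c(Br)cc(OCc4ccccc4)cc3OCc3ccccc3)cc2)c1 | intermediate
15 | (1S)-carbinol from 14, either configuration at the silyloxy carbon | N#Cc1ccc(OCc2ccccc2)c(Oc2ccc([C@@H](O)CC(O[Si](C)(C)C(C)(C)C)c3c(Br)cc(OCc4ccccc4)cc3OCc3ccccc3)cc2)c1 | intermediate
16 | 4-(benzyloxy)-3-{4-[(2S)-5,7-bis(benzyloxy)-4-(tert-butyldimethylsilyloxy)chroman-2-yl]phenoxy}benzonitrile, either configuration at C4 | N#Cc1ccc(OCc2ccccc2)c(Oc2ccc([C@@H]3CC(O[Si](C)(C)C(C)(C)C)c4c(OCc5ccccc5)cc(OCc5ccccc5)cc4O3)cc2)c1 | intermediate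
17 | N-lithio ketimine from 16 and methyllithium | CC(=N[Li])c1ccc(OCc2ccccc2)c(Oc2ccc([C@@H]3CC(O[Si](C)(C)C(C)(C)C)c4c(OCc5ccccc5)cc(OCc5ccccc5)cc4O3)cc2)c1 | intermediate
18 | 1-[4-(benzyloxy)-3-{4-[(2S)-5,7-bis(benzyloxy)-4-(tert-butyldimethylsilyloxy)chroman-2-yl]phenoxy}phenyl]ethanone | CC(=O)c1ccc(OCc2ccccc2)c(Oc2ccc([C@@H]3CC(O[Si](C)(C)C(C)(C)C)c4c(OCc5ccccc5)cc(OCc5ccccc5)cc4O3)cc2)c1 | intermediate
19 | lithium enolate of 18 | [Li+].[O-]C(=C)c1ccc(OCc2ccccc2)c(Oc2ccc([C@@H]3CC(O[Si](C)(C)C(C)(C)C)c4c(OCc5ccccc5)cc(OCc5ccccc5)cc4O3)cc2)c1 | intermediate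
20 | beta-hydroxy ketone of unit 1 (2-bromo-4,6-dimethoxyphenyl carbinol), unit 2 as (2S)-4-silyloxyflavan | COc1cc(Br)c(C(O)CC(=O)c2ccc(OCc3ccccc3)c(Oc3ccc([C@@H]4CC(O[Si](C)(C)C(C)(C)C)c5c(OCc6ccccc6)cc(OCc6ccccc6)cc5O4)cc3)c2)c(OC)c1 | intermediate
21 | tert-butyldimethylsilyl ether of 20 | COc1cc(Br)c(C(CC(=O)c2ccc(OCc3ccccc3)c(Oc3ccc([C@@H]4CC(O[Si](C)(C)C(C)(C)C)c5c(OCc6ccccc6)cc(OCc6ccccc6)cc5O4)cc3)c2)O[Si](C)(C)C(C)(C)C)c(OC)c1 | intermediate
22 | (1S)-carbinol with 2-bromo-4,6-dimethoxyphenyl silyloxy chain, unit 2 as (2S)-4-silyloxyflavan | O[C@H](c1ccc(OCc2ccccc2)c(Oc2ccc([C@@H]3CC(O[Si](C)(C)C(C)(C)C)c4c(OCc5ccccc5)cc(OCc5ccccc5)cc4O3)cc2)c1)CC(O[Si](C)(C)C(C)(C)C)c1c(Br)cc(OC)cc1OC | intermediate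
23 | protected bis(4-silyloxyflavan), 2S in both units, either configuration at each C4 | COc1cc(OC)c2c(c1)O[C@H](c1ccc(OCc3ccccc3)c(Oc3ccc([C@@H]4CC(O[Si](C)(C)C(C)(C)C)c5c(OCc6ccccc6)cc(OCc6ccccc6)cc5O4)cc3)c1)CC2O[Si](C)(C)C(C)(C)C | intermediate
24 | bis(flavan-4-ol), 2S in both units, either configuration at each C4 | COc1cc(OC)c2c(c1)O[C@H](c1ccc(OCc3ccccc3)c(Oc3ccc([C@@H]4CC(O)c5c(OCc6ccccc6)cc(OCc6ccccc6)cc5O4)cc3)c1)CC2O | intermediate
25 | protected bis-flavanone (5,7-dimethoxy in unit 1, three benzyl ethers), 2S in both units | COc1cc(OC)c2c(c1)O[C@H](c1ccc(OCc3ccccc3)c(Oc3ccc([C@@H]4CC(=O)c5c(OCc6ccccc6)cc(OCc6ccccc6)cc5O4)cc3)c1)CC2=O | intermediate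
26 | 7-O-methyltetrahydroochnaflavone | COc1cc(O)c2c(c1)O[C@H](c1ccc(O)c(Oc3ccc([C@@H]4CC(=O)c5c(O)cc(O)cc5O4)cc3)c1)CC2=O | target

**Count and risks**

Total: 17 steps. Longest linear sequence: 14 steps (steps 4 to 17 from 3,4-dihydroxybenzonitrile 8; the branch through steps 1 and 2 is equally long).

Most likely to fail:

1. Step 14 (key ring closure). The palladium alkoxide may undergo beta-hydride elimination, returning the aryl ketone and a debrominated arene, or C–O reductive elimination may be too slow at the crowded arylpalladium centre. The fallback closes the same pyran ring from the other side, forming O1–C2 with inversion. It sets out from ketone 21. Transfer hydrogenation with RuCl(p-cymene)[(R,R)-TsDPEN] and HCO2H/Et3N should give the (R)-carbinol F1. Miyaura borylation (PdCl2(dppf), B2pin2, KOAc, dioxane, 80 °C) should replace bromine and give the pinacol boronate F2, and NaBO3·4H2O in THF/H2O should oxidise it to the phenol F3. An intramolecular Mitsunobu etherification (PPh3, diisopropyl azodicarboxylate, THF, 0 °C) should then displace the activated C2 hydroxyl by the phenol oxygen with inversion. This gives the (2S)-flavan 23, where the route is rejoined.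

2. Step 17 (global ether cleavage). Ether cleavage may be incomplete or unselective, benzyl cations may alkylate the freed, electron-rich ring A of unit 2, or the Lewis acid may open a pyranone ring with loss of C2 configuration. The fallback separates the two kinds of ether cleavage and sets out from 25. Hydrogenolysis (H2, Pd/C, EtOAc/MeOH, rt) should remove the three benzyl ethers without generating cations and give the 5-O-methyl tetraphenol F4. Selective demethylation peri to the carbonyl group with AlCl3 in MeCN at rt should then give 26.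

3. Step 11 (aldol on the advanced ketone; the same concern applies to step 6). The lithium aldolate of a di-ortho-substituted, donor-rich aldehyde may revert by retro-aldol cleavage or dehydrate, and addition to the deactivated aldehyde may be slow. The fallback accepts the dehydration and installs the C4 oxygen afterwards; it sets out from 18 and 7. Claisen–Schmidt condensation (KOH, EtOH/THF, rt) should give the (E)-chalcone F5. Copper-catalysed conjugate borylation (CuCl, NaOtBu, bis[2-(diphenylphosphino)phenyl] ether, B2pin2, MeOH, THF, rt) should give the beta-boryl ketone F6. Oxidation with NaBO3·4H2O in THF/H2O should then give beta-hydroxy ketone 20, where the route is rejoined.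

**Further compounds**

F1 | step 14 | (1R)-epimer of carbinol 22 | O[C@@H](c1ccc(OCc2ccccc2)c(Oc2ccc([C@@H]3CC(O[Si](C)(C)C(C)(C)C)c4c(OCc5ccccc5)cc(OCc5ccccc5)cc4O3)cc2)c1)CC(O[Si](C)(C)C(C)(C)C)c1c(Br)cc(OC)cc1OC
F2 | step 14 | pinacol boronate from F1 (boron in place of bromine) | O[C@@H](c1ccc(OCc2ccccc2)c(Oc2ccc([C@@H]3CC(O[Si](C)(C)C(C)(C)C)c4c(OCc5ccccc5)cc(OCc5ccccc5)cc4O3)cc2)c1)CC(O[Si](C)(C)C(C)(C)C)c1c(B2OC(C)(C)C(C)(C)O2)cc(OC)cc1OC
F3 | step 14 | phenol from F2 (2-hydroxy-4,6-dimethoxyphenyl silyloxy chain, (1R)-carbinol) | O[C@@H](c1ccc(OCc2ccccc2)c(Oc2ccc([C@@H]3CC(O[Si](C)(C)C(C)(C)C)c4c(OCc5ccccc5)cc(OCc5ccccc5)cc4O3)cc2)c1)CC(O[Si](C)(C)C(C)(C)C)c1c(O)cc(OC)cc1OC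
F4 | step 17 | 5-O-methyl ether of the target (unit 1 5,7-dimethoxy, all other phenols free) | COc1cc(OC)c2c(c1)O[C@H](c1ccc(O)c(Oc3ccc([C@@H]4CC(=O)c5c(O)cc(O)cc5O4)cc3)c1)CC2=O
F5 | step 11 | (E)-chalcone from 18 and 7 | COc1cc(Br)c(/C=C/C(=O)c2ccc(OCc3ccccc3)c(Oc3ccc([C@@H]4CC(O[Si](C)(C)C(C)(C)C)c5c(OCc6ccccc6)cc(OCc6ccccc6)cc5O4)cc3)c2)c(OC)c1
F6 | step 11 | beta-(pinacolboryl) ketone from F5 | COc1cc(Br)c(C(CC(=O)c2ccc(OCc3ccccc3)c(Oc3ccc([C@@H]4CC(O[Si](C)(C)C(C)(C)C)c5c(OCc6ccccc6)cc(OCc6ccccc6)cc5O4)cc3)c2)B2OC(C)(C)C(C)(C)O2)c(OC)c1
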